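(All runs are calculated from invented constants; noise was put on by code.)

At 6.0 min you are reading the tail of X, so the useful count is how many lifetimes of X lie between the last firm reading and that time.

| flask | D | G | J | remark | time |
|---|---|---|---|---|---|
| Tuesday's | 0.13 M | 0.51 M | 26 mM | run made earlier |  |
| Wednesday's | 0.62 M | 0.51 M | 26 mM | run made earlier |  |
| Saturday's | 2.4 M | 0.51 M | 26 mM | run made earlier |  |
| red | 0.15 M | 0.510 M | 26 mM |  | 6.0 min |
| amber | 0.30 M | 0.510 M | 26 mM |  | 6.0 min |
| blue | 0.60 M | 0.510 M | 26 mM |  | 6.0 min |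
| teal | 1.5 M | 0.510 M | 26 mM |  | 6.0 min |
| ochre | 2.5 M | 0.510 M | 26 mM |  | 6.0 min |

| Tuesday's: time / min | Tuesday's: X / % | Wednesday's: time / min | Wednesday's: X / % | Saturday's: time / min | Saturday's: X / % |
|---|---|---|---|---|---|
| 0.500 | 20.0 | 1.50 | 17.8 | 0.500 | 11.5 |
| 1.00 | 23.6 | 3.00 | 10.4 | 1.00 | 9.9 |
| 2.50 | 17.0 | 5.00 | 5.1 | 2.50 | 2.5 |
| 6.00 | 6.1 | 6.00 | 5.5 | 6.00 | 0.1 |

(readings scatter by 0.5 percentage points)

- what was read earlier has a scatter of 0.5 percentage points, one standard deviation
- "hardly changes" means that all values lie within two and a half points (for a concentration: within two and a half percent of the largest)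

* [X] at the end for red, amber, blue, teal, ochre, in this order
* the course of these numbers from the first flask to the last (rises all the way / hardly changes / rises, then falls / falls, then rises / falls all the way)

Saturday's X falls from 9.9% at 1.00 min to 2.5% at 2.50 min, which gives 1.09 min for the tail lifetime of X, the gap between two readings past the peak divided by the natural logarithm of their ratio.

Ochre is Saturday's neighbour, with D at 2.5 M against 2.4 M and the same G and J. In ochre D is charged in excess over G, so G is the limiting reagent. From Saturday's 2.50 min to 6.0 min there are 3.21 lifetimes. Tuesday, with D at 0.13 M, has a longer tail lifetime of 3.41 min, so the same stretch holds 1.02 lifetimes. That count is the logarithm of Tuesday's own two readings, so it describes the fall from 17.0% to 6.1% and does not explain it. The gap between the two runs at the end is made of two parts, because Tuesday already stands higher at 2.50 min, with 17.0% against Saturday's 2.5%, and its count is smaller. Saturday's last reading, 0.1%, carries a scatter of 0.5 percentage points, so the count from the firmer reading is what I would trust. Carried onto ochre's charge, my own reckoning gives 0.00252 M.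

The forecast is a little lower at ochre. Its row is 0.0092 M, 0.018 M, 0.031 M, 0.015 M, 0.002 M, with the course "rises, then falls", on the ground that "G caps formation, D is left over, and the leftover D destroys X".

    D + G ⇌ X (K = 2.80 L mol⁻¹, k = 0.0240 L mol⁻¹ s⁻¹)
    D + G ⇌ E (K = 4.10 L mol⁻¹, k = 3.50 × 10⁻⁴ L mol⁻¹ s⁻¹)
    X + J ⇌ E + J, rate k3*[J]*[X] forward; the back reaction follows from the equilibrium constant (k = 0.120 L mol⁻¹ s⁻¹)
    X → Q (k = 0.0140 s⁻¹)

Ochre ends at 0.0117 M, in the row 0.00891 M, 0.0176 M, 0.0268 M, 0.0159 M, 0.0117 M, whose course is "rises, then falls". At 6.00 min ochre holds more E than X, 2.41% against 0.468% of the D charged. From 3.00 min to 6.00 min the lifetime of 1.09 min counts 2.75, yet ochre's X falls from 1.96% to 0.468%, a logarithm of 1.43. Over that stretch in red, Tuesday's lifetime counts 0.880, and red's X falls from 14.3% to 5.94%, a logarithm of 0.879.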